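**Retrosynthetic overview**

Locants follow the daucane skeleton: C1 = methyl‑bearing ring‑fusion carbon, C2/C3 = ring CH2, C4 = C(OH)(i‑Pr), C5 = ring‑fusion CH, C6 = aroyloxy CH, C7 = CH2, C8(CH3)=C9, C10 = isovaleryloxy CH; five‑membered ring C1–C5, seven‑membered ring C1/C5–C10.
Endgame: the two esters go on last; C6–OH comes from hydroxyl‑directed reduction of a C6 ketone; C4–OH/C5–H from epoxidation and SmI2 opening of a tetrasubstituted C4=C5–C6=O enone; C10–OH/C8=C9 from epoxide–selenoxide transposition of a C9=C10 alkene; the isopropyl group from organocerium addition and hydrolytic transposition of a vinylogous silyl ester.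
Key disconnection: the ring‑fusion bond C1–C5 (carbenoid cyclopropanation of the C1=C10 alkene) together with C7–C8 (Cope rearrangement); a temporary C5–C10 cyclopropane bond holds the two vinyl arms cis and is cleaved in the same operation; the precursor is the acyclic siloxyvinyl diazo ketone 9.
Enabling feature: C5 lies between the oxygen‑bearing C4 (five‑membered ring) and C6 (seven‑membered ring), so it is the central carbon of a latent 1,3‑dicarbonyl and can be the diazo (carbenoid) carbon, while C1 is the methyl‑substituted inner carbon of the C1–C10–C9–C8 diene unit of the seven‑membered ring.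
Ring order: five‑membered ring and cyclopropane first (C1–C5, C5–C10), then the seven‑membered ring (C7–C8 formed, C5–C10 broken); 9 is built from crotonaldehyde, triethyl 2‑phosphonopropionate and pentane‑2,4‑dione.

Key step: step 7

Remark: "upper face" means the face of the bicyclic skeleton opposite to the C1 methyl group; the enantiomer of Rh2(PTAD)4 that gives 11 in step 7 is chosen by trial.

**Route**

Step 1
Reactants: 1 (2E)-but-2-enal; 2 triethyl 2-phosphonopropionate
Product: 3 ethyl (2E,4E)-2-methylhexa-2,4-dienoate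
Conditions: NaH, THF, 0 → 23 °C
Reagents that add atoms: none
Why: Horner–Wadsworth–Emmons olefination with the stabilized α‑methyl phosphonate anion should give the (E)‑trisubstituted enoate under thermodynamic control while the (E)‑alkene of 1 is carried over, so the (2E,4E)‑diene geometry needed in step 7 is fixed here.

Step 2
Reactants: 3 ethyl (2E,4E)-2-methylhexa-2,4-dienoate
Product: 4 (2E,4E)-2-methylhexa-2,4-dien-1-ol
Conditions: i‑Bu2AlH (2.2 equiv), CH2Cl2, −78 °C; aq. potassium sodium tartrate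
Reagents that add atoms: none
Why: 1,2‑reduction of the conjugated ester by the aluminium hydride at low temperature should give the dienyl alcohol without touching the diene or its geometry.

Step 3
Reactants: 4 (2E,4E)-2-methylhexa-2,4-dien-1-ol
Product: 5 (2E,4E)-1-bromo-2-methylhexa-2,4-diene
Conditions: PBr3 (0.4 equiv), Et2O, −10 °C; used crude
Reagents that add atoms: phosphorus tribromide (BrP(Br)Br)
Why: conversion of the primary allylic alcohol into the bromide through its phosphite ester (SN2 by bromide) should give the conjugated primary dienyl bromide, which is also the thermodynamically preferred allylic isomer.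

Step 4
Reactants: 5 (2E,4E)-1-bromo-2-methylhexa-2,4-diene; 6 pentane-2,4-dione
Product: 7 (7E,9E)-7-methylundeca-7,9-diene-2,4-dione
Conditions: 6, NaH then n‑BuLi, THF, 0 °C; 5, −78 → 0 °C; 1 M aq. HCl
Reagents that add atoms: none
Why: the 1,3‑diketone dianion alkylates at its terminal, more basic carbon by SN2 at the primary allylic bromide (dianion γ‑alkylation), which joins C3 to C2 and leaves both alkene geometries untouched.

Step 5
Reactants: 7 (7E,9E)-7-methylundeca-7,9-diene-2,4-dione
Product: 8 (7E,9E)-3-diazo-7-methylundeca-7,9-diene-2,4-dione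
Conditions: 4-acetamidobenzenesulfonyl azide, Et3N, MeCN, 0 → 23 °C
Reagents that add atoms: 4-acetamidobenzenesulfonyl azide (CC(=O)Nc1ccc(cc1)S(=O)(=O)N=[N+]=[N-])
Why: Regitz diazo transfer to the acidic central carbon of the 1,3‑diketone should give the 2‑diazo‑1,3‑diketone, which places the diazo group on the future C5.

Step 6
Reactants: 8 (7E,9E)-3-diazo-7-methylundeca-7,9-diene-2,4-dione
Product: 9 (7E,9E)-2-[(tert-butyldimethylsilyl)oxy]-3-diazo-7-methylundeca-1,7,9-trien-4-one
Conditions: LiN(SiMe3)2 (1.05 equiv), THF, −78 °C; TBSOTf, −78 → −40 °C; used crude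
Reagents that add atoms: tert-butyldimethylsilyl trifluoromethanesulfonate (CC(C)(C)[Si](C)(C)OS(=O)(=O)C(F)(F)F)
Why: kinetic deprotonation by the hindered amide base should occur at the acetyl methyl group rather than at the C3 methylene, and O‑silylation of that enolate (silyl enol ether formation) turns the acetyl group into the 2‑siloxyvinyl donor arm (C6=C7) of the carbenoid precursor.

Step 7
Reactants: 9 (7E,9E)-2-[(tert-butyldimethylsilyl)oxy]-3-diazo-7-methylundeca-1,7,9-trien-4-one
Product: 11 (3aR,6R)-8-[(tert-butyldimethylsilyl)oxy]-3a,6-dimethyl-3,3a,6,7-tetrahydroazulen-1(2H)-one, via divinylcyclopropane 10 (not isolated)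
Conditions: Rh2(PTAD)4 (dirhodium tetrakis[(adamantan-1-yl)(phthalimido)acetate], 1 mol %; the enantiomer that delivers the drawn configuration), hexanes, slow addition of 9, 0 → 23 °C; then toluene, 80 °C
Reagents that add atoms: none
Why: Loss of N2 from 9 at the rhodium catalyst gives a donor/acceptor (siloxyvinyl/acyl) carbenoid whose carbene carbon, the future C5, adds to the proximal methyl‑bearing C1=C10 alkene of the tethered diene; this forms the C1–C5 bond and closes the five‑membered ring as a bicyclo[3.1.0]hexan‑2‑one (intramolecular [2+1] addition across the three‑atom tether C2–C3–C4), and the cis‑divinylcyclopropane 10 then undergoes a [3,3]‑sigmatropic (Cope) ring expansion through a boat transition state that forms C7–C8, breaks the temporary C5–C10 bond and so closes the seven‑membered ring. The closest known reaction type is the intramolecular tandem cyclopropanation/Cope rearrangement (formal [4+3] cycloaddition) of vinyl diazo carbonyl compounds with tethered dienes, together with the siloxy‑divinylcyclopropane route to hydroazulenes. The quaternary stereocentre C1 is set in the cyclopropanation by the chiral rhodium carboxylate, which selects the enantiotopic face of the C1=C10 alkene; the suprafacial addition to the (E)‑alkene places the propenyl group exo, hence cis to the siloxyvinyl group, as the Cope step requires. The C8 stereocentre follows from the boat transition state, in which the (E)‑methyl of the propenyl terminus points outward and ends trans to the C1 methyl; this centre is erased in step 10 and serves only to put H8 on the face needed there. The step needs site selectivity for the proximal trisubstituted alkene over the distal alkene and over C–H insertion, which the five‑membered‑ring tether and the 2‑siloxy group (it suppresses vinylogous reactivity of the carbenoid) should secure; heating is expected to be needed because the C1 methyl lies syn to both vinyl groups in the boat.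

Step 8
Reactants: 11 (3aR,6R)-8-[(tert-butyldimethylsilyl)oxy]-3a,6-dimethyl-3,3a,6,7-tetrahydroazulen-1(2H)-one; 12 isopropyllithium
Product: 14 (6R,8aR)-6,8a-dimethyl-3-(propan-2-yl)-1,2,6,8a-tetrahydroazulen-4(5H)-one, via carbinol 13 (not isolated)
Conditions: CeCl3 (anhydrous), 12, THF, −78 °C; then 1 M aq. HCl, THF, 0 → 23 °C
Reagents that add atoms: none
Why: Stork–Danheiser sequence, in which the weakly basic organocerium reagent adds 1,2 to the C4 carbonyl of the vinylogous silyl ester and acid then hydrolyses the silyl enol ether and eliminates the tertiary hydroxyl, so that the carbonyl is transposed to C6 and the tetrasubstituted C4=C5 enone carrying the isopropyl group is obtained (the carbinol configuration of 13 is lost and need not be controlled).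

Step 9
Reactants: 14 (6R,8aR)-6,8a-dimethyl-3-(propan-2-yl)-1,2,6,8a-tetrahydroazulen-4(5H)-one
Product: 15 (6R,7R,8S,8aS)-7,8-epoxy-6,8a-dimethyl-3-(propan-2-yl)-1,2,6,7,8,8a-hexahydroazulen-4(5H)-one
Conditions: mCPBA, NaHCO3, CH2Cl2, 0 °C
Reagents that add atoms: 3-chloroperoxybenzoic acid (OOC(=O)c1cccc(Cl)c1)
Why: Prilezhaev epoxidation should be chemoselective for the isolated cis‑disubstituted C9=C10 alkene over the electron‑poor tetrasubstituted enone, and the peracid should approach the convex upper face of the boat‑shaped cycloheptadiene, anti to the C1 methyl that occupies the concave side (the C8 methyl is pseudo‑equatorial), which puts the oxygen on the face required at C10.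

Step 10
Reactants: 15 (6R,7R,8S,8aS)-7,8-epoxy-6,8a-dimethyl-3-(propan-2-yl)-1,2,6,7,8,8a-hexahydroazulen-4(5H)-one
Product: 18 (8R,8aS)-8-hydroxy-6,8a-dimethyl-3-(propan-2-yl)-1,2,8,8a-tetrahydroazulen-4(5H)-one, via hydroxy selenide 16 (not isolated), via selenoxide 17 (not isolated)
Conditions: (PhSe)2, NaBH4, EtOH, 0 → 23 °C; then 30% aq. H2O2, pyridine, THF, 0 → 23 °C
Reagents that add atoms: none
Why: the selenolate opens the epoxide by SN2 attack at C9, the carbon remote from the quaternary C1, so that the C10–O bond and its configuration are kept, and the selenoxide then undergoes syn‑elimination toward the cis C8–H and away from the carbinol carbon, which moves the double bond to C8=C9 and removes the C8 stereocentre (epoxide to allylic alcohol transposition through a β‑hydroxy selenide).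

Step 11
Reactants: 18 (8R,8aS)-8-hydroxy-6,8a-dimethyl-3-(propan-2-yl)-1,2,8,8a-tetrahydroazulen-4(5H)-one
Product: 19 (3S,3aS,8R,8aR)-3,3a-epoxy-8-hydroxy-6,8a-dimethyl-3-(propan-2-yl)-1,2,3,3a,8,8a-hexahydroazulen-4(5H)-one
Conditions: t‑BuOOH, n‑BuLi, THF, −78 → −20 °C
Reagents that add atoms: tert-butyl hydroperoxide (CC(C)(C)OO)
Why: Weitz–Scheffer nucleophilic epoxidation, in which the lithium peroxide adds to the β‑carbon C4 of the s‑cis enone and the enolate closes on oxygen from the upper face, opposite the pseudo‑axial C1 methyl and on the side where the C10 lithium alkoxide can guide the reagent, so that the C4–O bond is formed cis to the C10 oxygen as the target requires, while the isolated C8=C9 alkene is inert to the nucleophilic oxidant.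

Step 12
Reactants: 19 (3S,3aS,8R,8aR)-3,3a-epoxy-8-hydroxy-6,8a-dimethyl-3-(propan-2-yl)-1,2,3,3a,8,8a-hexahydroazulen-4(5H)-one; 20 3-methylbutanoic anhydride
Product: 21 (3S,3aS,8R,8aR)-3,3a-epoxy-6,8a-dimethyl-4-oxo-3-(propan-2-yl)-1,2,3,3a,4,5,8,8a-octahydroazulen-8-yl 3-methylbutanoate
Conditions: 20, Et3N, DMAP (cat.), CH2Cl2, 23 → 40 °C
Reagents that add atoms: none
Why: nucleophile‑catalysed acylation of the only hydroxyl group installs the C10 isovalerate without any selectivity problem and without touching the stereocentres.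

Step 13
Reactants: 21 (3S,3aS,8R,8aR)-3,3a-epoxy-6,8a-dimethyl-4-oxo-3-(propan-2-yl)-1,2,3,3a,4,5,8,8a-octahydroazulen-8-yl 3-methylbutanoate
Product: 22 (3S,3aR,8R,8aS)-3-hydroxy-6,8a-dimethyl-4-oxo-3-(propan-2-yl)-1,2,3,3a,4,5,8,8a-octahydroazulen-8-yl 3-methylbutanoate
Conditions: SmI2 (2.5 equiv), THF/MeOH, −78 °C
Reagents that add atoms: none
Why: SmI2 reduces the ketone to a ketyl that cleaves the α C5–O bond (reductive opening of an α,β‑epoxy ketone to the aldol), which leaves the C4–O bond and its configuration untouched, and the samarium enolate should be protonated at C5 on the upper face held by the chelated C4 alkoxide, anti to the C1 methyl, to give the trans ring fusion that is also expected to be the thermodynamic outcome at this epimerizable centre.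

Step 14
Reactants: 22 (3S,3aR,8R,8aS)-3-hydroxy-6,8a-dimethyl-4-oxo-3-(propan-2-yl)-1,2,3,3a,4,5,8,8a-octahydroazulen-8-yl 3-methylbutanoate
Product: 23 (3S,3aS,4R,8R,8aS)-3,4-dihydroxy-6,8a-dimethyl-3-(propan-2-yl)-1,2,3,3a,4,5,8,8a-octahydroazulen-8-yl 3-methylbutanoate
Conditions: Me4NBH(OAc)3, MeCN/AcOH (1:1), −30 °C
Reagents that add atoms: none
Why: Evans–Saksena reduction, in which the C4 hydroxyl exchanges onto boron and delivers hydride intramolecularly to the upper face of the C6 ketone through a chair transition state, should give the 1,3‑anti diol, which is the C4/C6 relationship of the target.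

Step 15
Reactants: 23 (3S,3aS,4R,8R,8aS)-3,4-dihydroxy-6,8a-dimethyl-3-(propan-2-yl)-1,2,3,3a,4,5,8,8a-octahydroazulen-8-yl 3-methylbutanoate; 24 4-(acetyloxy)benzoyl chloride
Product: 25 (3S,3aS,4R,8R,8aS)-3-hydroxy-6,8a-dimethyl-8-[(3-methylbutanoyl)oxy]-3-(propan-2-yl)-1,2,3,3a,4,5,8,8a-octahydroazulen-4-yl 4-(acetyloxy)benzoate
Conditions: 24, Et3N, DMAP (cat.), CH2Cl2, 0 → 23 °C
Reagents that add atoms: none
Why: acylation with the acid chloride should take place only at the secondary C6 hydroxyl because the tertiary C4 hydroxyl is too hindered, and the configuration at C6 is retained since the C–O bond is not broken.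

Step 16
Reactants: 25 (3S,3aS,4R,8R,8aS)-3-hydroxy-6,8a-dimethyl-8-[(3-methylbutanoyl)oxy]-3-(propan-2-yl)-1,2,3,3a,4,5,8,8a-octahydroazulen-4-yl 4-(acetyloxy)benzoate
Product: 26 (3S,3aS,4R,8R,8aS)-3-hydroxy-6,8a-dimethyl-8-[(3-methylbutanoyl)oxy]-3-(propan-2-yl)-1,2,3,3a,4,5,8,8a-octahydroazulen-4-yl 4-hydroxybenzoate
Conditions: K2CO3 (cat.), MeOH, 0 °C
Reagents that add atoms: none
Why: base‑catalysed methanolysis cleaves the phenolic acetate much faster than the two hindered esters of secondary alcohols (the phenoxide leaving group makes the aryl acetate the most reactive acyl group), which frees the phenol without touching a stereocentre.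

**Compound list**

1 | (2E)-but-2-enal | C/C=C/C=O | starting material
2 | triethyl 2-phosphonopropionate | CCOC(=O)C(C)P(=O)(OCC)OCC | starting material
3 | ethyl (2E,4E)-2-methylhexa-2,4-dienoate | CCOC(=O)/C(C)=C/C=C/C | intermediate
4 | (2E,4E)-2-methylhexa-2,4-dien-1-ol | OC/C(C)=C/C=C/C | intermediate
5 | (2E,4E)-1-bromo-2-methylhexa-2,4-diene | BrC/C(C)=C/C=C/C | intermediate
6 | pentane-2,4-dione | CC(=O)CC(C)=O | starting material
7 | (7E,9E)-7-methylundeca-7,9-diene-2,4-dione | CC(=O)CC(=O)CC/C(C)=C/C=C/C | intermediate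
8 | (7E,9E)-3-diazo-7-methylundeca-7,9-diene-2,4-dione | CC(=O)C(=[N+]=[N-])C(=O)CC/C(C)=C/C=C/C | intermediate
9 | (7E,9E)-2-[(tert-butyldimethylsilyl)oxy]-3-diazo-7-methylundeca-1,7,9-trien-4-one | C=C(O[Si](C)(C)C(C)(C)C)C(=[N+]=[N-])C(=O)CC/C(C)=C/C=C/C | intermediate
10 | (1S,5R,6R)-1-{1-[(tert-butyldimethylsilyl)oxy]ethenyl}-5-methyl-6-[(1E)-prop-1-en-1-yl]bicyclo[3.1.0]hexan-2-one (cis-divinylcyclopropane, not isolated) | C/C=C/[C@@H]1[C@@]2(C)CCC(=O)[C@@]12C(=C)O[Si](C)(C)C(C)(C)C | intermediate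
11 | (3aR,6R)-8-[(tert-butyldimethylsilyl)oxy]-3a,6-dimethyl-3,3a,6,7-tetrahydroazulen-1(2H)-one (C8 methyl trans to C1 methyl) | C[C@H]1C=C[C@@]2(C)CCC(=O)C2=C(O[Si](C)(C)C(C)(C)C)C1 | intermediate
12 | isopropyllithium | [Li]C(C)C | starting material
13 | (3aR,6R)-8-[(tert-butyldimethylsilyl)oxy]-3a,6-dimethyl-1-(propan-2-yl)-1,2,3,3a,6,7-hexahydroazulen-1-ol (carbinol configuration not controlled, not isolated) | C[C@H]1C=C[C@@]2(C)CCC(O)(C(C)C)C2=C(O[Si](C)(C)C(C)(C)C)C1 | intermediate
14 | (6R,8aR)-6,8a-dimethyl-3-(propan-2-yl)-1,2,6,8a-tetrahydroazulen-4(5H)-one | C[C@H]1C=C[C@@]2(C)CCC(C(C)C)=C2C(=O)C1 | intermediate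
15 | (6R,7R,8S,8aS)-7,8-epoxy-6,8a-dimethyl-3-(propan-2-yl)-1,2,6,7,8,8a-hexahydroazulen-4(5H)-one (epoxide on the upper face) | C[C@H]1[C@H]2O[C@H]2[C@@]2(C)CCC(C(C)C)=C2C(=O)C1 | intermediate
16 | (6R,7S,8S,8aS)-8-hydroxy-6,8a-dimethyl-7-(phenylselanyl)-3-(propan-2-yl)-1,2,6,7,8,8a-hexahydroazulen-4(5H)-one (not isolated) | C[C@H]1[C@H]([Se]c2ccccc2)[C@@H](O)[C@@]2(C)CCC(C(C)C)=C2C(=O)C1 | intermediate
17 | Se-oxide of 16 (configuration at selenium not defined, not isolated) | C[C@H]1[C@H]([Se](=O)c2ccccc2)[C@@H](O)[C@@]2(C)CCC(C(C)C)=C2C(=O)C1 | intermediate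
18 | (8R,8aS)-8-hydroxy-6,8a-dimethyl-3-(propan-2-yl)-1,2,8,8a-tetrahydroazulen-4(5H)-one | CC1=C[C@@H](O)[C@@]2(C)CCC(C(C)C)=C2C(=O)C1 | intermediate
19 | (3S,3aS,8R,8aR)-3,3a-epoxy-8-hydroxy-6,8a-dimethyl-3-(propan-2-yl)-1,2,3,3a,8,8a-hexahydroazulen-4(5H)-one (epoxide on the upper face) | CC1=C[C@@H](O)[C@@]2(C)CC[C@@]3(C(C)C)O[C@@]23C(=O)C1 | intermediate
20 | 3-methylbutanoic anhydride | CC(C)CC(=O)OC(=O)CC(C)C | starting material
21 | (3S,3aS,8R,8aR)-3,3a-epoxy-6,8a-dimethyl-4-oxo-3-(propan-2-yl)-1,2,3,3a,4,5,8,8a-octahydroazulen-8-yl 3-methylbutanoate | CC1=C[C@@H](OC(=O)CC(C)C)[C@@]2(C)CC[C@@]3(C(C)C)O[C@@]23C(=O)C1 | intermediate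
22 | (3S,3aR,8R,8aS)-3-hydroxy-6,8a-dimethyl-4-oxo-3-(propan-2-yl)-1,2,3,3a,4,5,8,8a-octahydroazulen-8-yl 3-methylbutanoate (trans ring fusion) | CC1=C[C@@H](OC(=O)CC(C)C)[C@@]2(C)CC[C@](O)(C(C)C)[C@@H]2C(=O)C1 | intermediate
23 | (3S,3aS,4R,8R,8aS)-3,4-dihydroxy-6,8a-dimethyl-3-(propan-2-yl)-1,2,3,3a,4,5,8,8a-octahydroazulen-8-yl 3-methylbutanoate | CC1=C[C@@H](OC(=O)CC(C)C)[C@@]2(C)CC[C@](O)(C(C)C)[C@@H]2[C@H](O)C1 | intermediate
24 | 4-(acetyloxy)benzoyl chloride | CC(=O)Oc1ccc(cc1)C(Cl)=O | starting material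
25 | (3S,3aS,4R,8R,8aS)-3-hydroxy-6,8a-dimethyl-8-[(3-methylbutanoyl)oxy]-3-(propan-2-yl)-1,2,3,3a,4,5,8,8a-octahydroazulen-4-yl 4-(acetyloxy)benzoate | CC1=C[C@@H](OC(=O)CC(C)C)[C@@]2(C)CC[C@](O)(C(C)C)[C@@H]2[C@H](OC(=O)c2ccc(OC(C)=O)cc2)C1 | intermediate
26 | (3S,3aS,4R,8R,8aS)-3-hydroxy-6,8a-dimethyl-8-[(3-methylbutanoyl)oxy]-3-(propan-2-yl)-1,2,3,3a,4,5,8,8a-octahydroazulen-4-yl 4-hydroxybenzoate | CC1=C[C@@H](OC(=O)CC(C)C)[C@@]2(C)CC[C@](O)(C(C)C)[C@@H]2[C@H](OC(=O)c2ccc(O)cc2)C1 | target

**Step count and risks**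

Total step count: 16. Longest linear sequence: 16 steps (1 and 2 to 26).

Steps most likely to fail:

Step 7. The chiral rhodium carboxylate may discriminate poorly between the enantiotopic faces of the C1=C10 alkene for a carbenoid whose acceptor is a ketone. The carbenoid may also be diverted (C–H insertion, dimerization), and the boat Cope rearrangement may stall because the C1 methyl is syn to both vinyl groups. The fallback sets out from 8 and comes back to the route at 11 (through 10). The acceptor/acceptor carbenoid of the diazo diketone 8 itself is cyclized with [Cu(MeCN)4]PF6 and a C2‑symmetric bis(oxazoline) ligand in CH2Cl2 (intramolecular cyclopropanation of a 2‑diazo‑1,3‑dicarbonyl compound; the ligand enantiomer is chosen to give the required antipode). This should give (1S,5R,6R)-1-acetyl-5-methyl-6-[(1E)-prop-1-en-1-yl]bicyclo[3.1.0]hexan-2-one F1. Its methyl ketone is then enolized kinetically (LiN(SiMe3)2, TBSOTf, THF, −78 °C) to give 10, which is kept cold, freed of metal salts and rearranged on its own in toluene at 80–110 °C to 11.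

Step 9. Facial selectivity of the peracid at C9=C10 may be poor because the C1 and C8 methyl groups flank this alkene on opposite faces; the wrong epoxide would give the C10 epimer after step 10. The fallback sets out from 14 and comes back at 22, and it postpones the oxidation until a hydroxyl group can direct it. The enone of 14 is epoxidized first (t‑BuOOH, DBU, CH2Cl2) to (3S,3aS,6R,8aR)-3,3a-epoxy-6,8a-dimethyl-3-(propan-2-yl)-1,2,3,3a,6,8a-hexahydroazulen-4(5H)-one F2. SmI2 in THF/MeOH opens it to (3S,3aR,6R,8aR)-3-hydroxy-6,8a-dimethyl-3-(propan-2-yl)-1,2,3,3a,6,8a-hexahydroazulen-4(5H)-one F3. Only then is the C9=C10 alkene epoxidized with mCPBA, now delivered to the upper face by hydrogen bonding to the C4 hydroxyl, to give (3S,3aR,6R,7R,8S,8aS)-7,8-epoxy-3-hydroxy-6,8a-dimethyl-3-(propan-2-yl)octahydroazulen-4(1H)-one F4. Selenolate opening gives (3S,3aR,6R,7S,8S,8aS)-3,8-dihydroxy-6,8a-dimethyl-7-(phenylselanyl)-3-(propan-2-yl)octahydroazulen-4(1H)-one F5, oxidation gives its Se-oxide F6, and syn‑elimination gives (3S,3aR,8R,8aS)-3,8-dihydroxy-6,8a-dimethyl-3-(propan-2-yl)-1,2,3,3a,8,8a-hexahydroazulen-4(5H)-one F7. Its only secondary hydroxyl (C10) is acylated with 20 (Et3N, DMAP) to give 22.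

Step 11. Conjugate addition of the peroxide anion to the fully substituted, isopropyl‑bearing C4 may be slow and may occur in part on the lower face; under the basic conditions the C8=C9 double bond may also migrate into conjugation with the C6 ketone. The fallback sets out from 18 and comes back at 21, and it replaces the nucleophilic epoxidation by an electrophilic one on a reduced, protected substrate. Compound 18 is acylated with 20 to (8R,8aS)-6,8a-dimethyl-4-oxo-3-(propan-2-yl)-1,2,4,5,8,8a-hexahydroazulen-8-yl 3-methylbutanoate F8. Luche reduction (NaBH4, CeCl3, MeOH, −78 °C; hydride anti to the C1 methyl) gives (4R,8R,8aS)-4-hydroxy-6,8a-dimethyl-3-(propan-2-yl)-1,2,4,5,8,8a-hexahydroazulen-8-yl 3-methylbutanoate F9. Silylation (TBSOTf, 2,6‑lutidine) gives (4R,8R,8aS)-4-[(tert-butyldimethylsilyl)oxy]-6,8a-dimethyl-3-(propan-2-yl)-1,2,4,5,8,8a-hexahydroazulen-8-yl 3-methylbutanoate F10. The now electron‑rich tetrasubstituted C4=C5 alkene is epoxidized with mCPBA on the upper face, away from both the C1 methyl and the C6 silyloxy group, to give (3S,3aR,4R,8R,8aR)-4-[(tert-butyldimethylsilyl)oxy]-3,3a-epoxy-6,8a-dimethyl-3-(propan-2-yl)-1,2,3,3a,4,5,8,8a-octahydroazulen-8-yl 3-methylbutanoate F11. Bu4NF frees (3S,3aR,4R,8R,8aR)-3,3a-epoxy-4-hydroxy-6,8a-dimethyl-3-(propan-2-yl)-1,2,3,3a,4,5,8,8a-octahydroazulen-8-yl 3-methylbutanoate F12, and Dess–Martin oxidation returns 21.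

Further compounds
F1 | step 7 | (1S,5R,6R)-1-acetyl-5-methyl-6-[(1E)-prop-1-en-1-yl]bicyclo[3.1.0]hexan-2-one | C/C=C/[C@@H]1[C@@]2(C)CCC(=O)[C@@]12C(C)=O
F2 | step 9 | (3S,3aS,6R,8aR)-3,3a-epoxy-6,8a-dimethyl-3-(propan-2-yl)-1,2,3,3a,6,8a-hexahydroazulen-4(5H)-one | C[C@H]1C=C[C@@]2(C)CC[C@@]3(C(C)C)O[C@@]23C(=O)C1
F3 | step 9 | (3S,3aR,6R,8aR)-3-hydroxy-6,8a-dimethyl-3-(propan-2-yl)-1,2,3,3a,6,8a-hexahydroazulen-4(5H)-one | C[C@H]1C=C[C@@]2(C)CC[C@](O)(C(C)C)[C@@H]2C(=O)C1
F4 | step 9 | (3S,3aR,6R,7R,8S,8aS)-7,8-epoxy-3-hydroxy-6,8a-dimethyl-3-(propan-2-yl)octahydroazulen-4(1H)-one | C[C@H]1[C@H]2O[C@H]2[C@@]2(C)CC[C@](O)(C(C)C)[C@@H]2C(=O)C1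
F5 | step 9 | (3S,3aR,6R,7S,8S,8aS)-3,8-dihydroxy-6,8a-dimethyl-7-(phenylselanyl)-3-(propan-2-yl)octahydroazulen-4(1H)-one | C[C@H]1[C@H]([Se]c2ccccc2)[C@@H](O)[C@@]2(C)CC[C@](O)(C(C)C)[C@@H]2C(=O)C1
F6 | step 9 | Se-oxide of F5 (configuration at selenium not defined) | C[C@H]1[C@H]([Se](=O)c2ccccc2)[C@@H](O)[C@@]2(C)CC[C@](O)(C(C)C)[C@@H]2C(=O)C1
F7 | step 9 | (3S,3aR,8R,8aS)-3,8-dihydroxy-6,8a-dimethyl-3-(propan-2-yl)-1,2,3,3a,8,8a-hexahydroazulen-4(5H)-one | CC1=C[C@@H](O)[C@@]2(C)CC[C@](O)(C(C)C)[C@@H]2C(=O)C1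
F8 | step 11 | (8R,8aS)-6,8a-dimethyl-4-oxo-3-(propan-2-yl)-1,2,4,5,8,8a-hexahydroazulen-8-yl 3-methylbutanoate | CC1=C[C@@H](OC(=O)CC(C)C)[C@@]2(C)CCC(C(C)C)=C2C(=O)C1
F9 | step 11 | (4R,8R,8aS)-4-hydroxy-6,8a-dimethyl-3-(propan-2-yl)-1,2,4,5,8,8a-hexahydroazulen-8-yl 3-methylbutanoate | CC1=C[C@@H](OC(=O)CC(C)C)[C@@]2(C)CCC(C(C)C)=C2[C@H](O)C1
F10 | step 11 | (4R,8R,8aS)-4-[(tert-butyldimethylsilyl)oxy]-6,8a-dimethyl-3-(propan-2-yl)-1,2,4,5,8,8a-hexahydroazulen-8-yl 3-methylbutanoate | CC1=C[C@@H](OC(=O)CC(C)C)[C@@]2(C)CCC(C(C)C)=C2[C@H](O[Si](C)(C)C(C)(C)C)C1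
F11 | step 11 | (3S,3aR,4R,8R,8aR)-4-[(tert-butyldimethylsilyl)oxy]-3,3a-epoxy-6,8a-dimethyl-3-(propan-2-yl)-1,2,3,3a,4,5,8,8a-octahydroazulen-8-yl 3-methylbutanoate | CC1=C[C@@H](OC(=O)CC(C)C)[C@@]2(C)CC[C@@]3(C(C)C)O[C@@]23[C@H](O[Si](C)(C)C(C)(C)C)C1
F12 | step 11 | (3S,3aR,4R,8R,8aR)-3,3a-epoxy-4-hydroxy-6,8a-dimethyl-3-(propan-2-yl)-1,2,3,3a,4,5,8,8a-octahydroazulen-8-yl 3-methylbutanoate | CC1=C[C@@H](OC(=O)CC(C)C)[C@@]2(C)CC[C@@]3(C(C)C)O[C@@]23[C@H](O)C1
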